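**Strategy**

The route rests on disconnecting ring B of the target at two neighbouring positions: the C1'–C2 bond to the furan carbon and the C2'–O bond of the future methyl ether. A 3,5-bis(methoxymethoxy)benzyne, released from an ortho-silyl aryl triflate, is inserted into the C–O bond of a racemic 2-arylpropanoic acid; one operation therefore gives an ortho-hydroxyaryl ketone in which C1' carries the acyl carbon (later C2 of the benzofuran), C2' carries the only free phenol, and C4'/C6' keep their protected oxygens. That phenol steers a reverse-prenyl ether/Claisen sequence to C3' and is then methylated; acid finally unmasks the phenols and closes the furan ring.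

Key step: step 8

Remark on numbering: ring B positions are primed (C1'–C6'); the benzofuran carries unprimed numbers.

Assumption: the α-carbon of 10 and of 12 and 14–18 is carried as the racemate; it becomes the sp2 carbon C3 of the benzofuran in step 12, and the target has no stereocentre.

**Route**

Step 1
Reactants: 1 phloroglucinol
Product: 2 3,5-bis(methoxymethoxy)phenol
Conditions: MOMCl (2.0 equiv), i-Pr2NEt (2.2 equiv), DMF, 0 °C → rt; chromatography removes mono- and tris-ethers
Reagents that add atoms: chloromethyl methyl ether, COCCl
Why: Williamson-type O-alkylation of a threefold-symmetric triphenol with a limiting amount of the chloro ether should give the bis-ether as the main part of a separable statistical mixture, and no regiochemical question arises because the three hydroxyls are equivalent.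

Step 2
Reactants: 2 3,5-bis(methoxymethoxy)phenol
Product: 3 3,5-bis(methoxymethoxy)phenyl N,N-diethylcarbamate
Conditions: ClCONEt2 (1.2 equiv), K2CO3, MeCN, reflux
Reagents that add atoms: N,N-diethylcarbamoyl chloride, CCN(CC)C(Cl)=O
Why: O-carbamoylation of the phenoxide (acyl substitution) installs the strongest oxygen-based directing group for the metalation that follows, and MOM ethers are inert to carbonate.

Step 3
Reactants: 3 3,5-bis(methoxymethoxy)phenyl N,N-diethylcarbamate
Product: 4 3,5-bis(methoxymethoxy)-2-(trimethylsilyl)phenyl N,N-diethylcarbamate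
Conditions: s-BuLi (1.1 equiv), TMEDA, THF, −78 °C; then TMSCl, −78 °C → rt
Reagents that add atoms: chlorotrimethylsilane, C[Si](C)(C)Cl
Why: Directed ortho-metalation should place lithium at C2, where the carbamate and the adjacent MOM ether cooperate (C2 and C6 are equivalent), and the low temperature holds back the anionic ortho-Fries shift before silylation.

Step 4
Reactants: 4 3,5-bis(methoxymethoxy)-2-(trimethylsilyl)phenyl N,N-diethylcarbamate
Product: 5 3,5-bis(methoxymethoxy)-2-(trimethylsilyl)phenol
Conditions: LiAlH4 (2 equiv), THF, 0 °C → 50 °C; Rochelle-salt work-up at pH ≥ 7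
Reagents that add atoms: none
Why: Reductive cleavage of the aryl carbamate (hydride addition to the carbonyl, loss of phenoxide) leaves MOM ethers and the aryl–silicon bond untouched, and the non-acidic work-up protects the electron-rich arylsilane from protodesilylation.

Step 5
Reactants: 5 3,5-bis(methoxymethoxy)-2-(trimethylsilyl)phenol
Product: 6 3,5-bis(methoxymethoxy)-2-(trimethylsilyl)phenyl trifluoromethanesulfonate
Conditions: PhNTf2 (1.2 equiv), DBU, MeCN, rt → 40 °C
Reagents that add atoms: N-phenylbis(trifluoromethanesulfonimide), O=S(=O)(N(c1ccccc1)S(=O)(=O)C(F)(F)F)C(F)(F)F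
Why: O-sulfonylation of the phenoxide with a mild triflyl donor should triflate even this silyl-flanked phenol without the strong electrophile that could attack the MOM acetals.

Step 6
Reactants: 7 2,4-dihydroxyphenylacetic acid
Product: 9 2-[2,4-bis(methoxymethoxy)phenyl]acetic acid, via methoxymethyl ester 8 (not isolated)
Conditions: MOMCl (3.6 equiv), i-Pr2NEt (4 equiv), DMF, 0 °C → rt; then LiOH, THF/MeOH/H2O, rt; cold 1 M HCl to pH 4
Reagents that add atoms: chloromethyl methyl ether, COCCl; lithium hydroxide, [Li+].[OH-]
Why: Exhaustive O-alkylation caps both phenols and the carboxylate, and saponification then frees only the acid because aryl MOM ethers are base-stable while the acylal-type MOM ester hydrolyses readily.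

Step 7
Reactants: 9 2-[2,4-bis(methoxymethoxy)phenyl]acetic acid
Product: 10 2-[2,4-bis(methoxymethoxy)phenyl]propanoic acid (racemic)
Conditions: LiN(i-Pr)2 (2.1 equiv), THF, −78 → 0 °C; MeI (1.05 equiv), −78 °C → rt; cold dilute HCl to pH 4
Reagents that add atoms: iodomethane, CI
Why: Alkylation of the carboxylic acid dianion (enediolate) at its benzylic α-carbon should stop at monomethylation, and the new stereocentre is formed as the racemate on purpose since it is erased in step 12.

Step 8
Reactants: 6 3,5-bis(methoxymethoxy)-2-(trimethylsilyl)phenyl trifluoromethanesulfonate; 10 2-[2,4-bis(methoxymethoxy)phenyl]propanoic acid (racemic)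
Product: 12 2-[2,4-bis(methoxymethoxy)phenyl]-1-[2-hydroxy-4,6-bis(methoxymethoxy)phenyl]propan-1-one (racemic), via aryne 11 (not isolated)
Conditions: CsF (4 equiv), 6 (1.5 equiv), THF, sealed tube, 125 °C
Reagents that add atoms: none
Why: Fluoride attacks silicon of 6 and expels triflate to give aryne 11; the cesium carboxylate of 10 adds through oxygen to the aryne carbon that is meta to both ethers, and the aryl anion formed next to the flanking ether attacks the ester carbonyl through a four-membered alkoxide that opens to the ortho-acyl phenoxide, so the C2'–O and C1'–C2 bonds form together. The closest known reaction type is the fluoride-promoted insertion of arynes into the C–O bond of carboxylic acids to give ortho-hydroxyaryl ketones, in effect an aryne O-arylation followed by an anionic Fries-type acyl shift. No ring is closed (the four-membered ring is transient) and no stereocentre is created; the α-methine of 10 is racemic and may epimerise without consequence. The step needs regioselectivity (oxygen distal, acyl proximal to the ether), which the MOM ether beside the triple bond secures by distorting the aryne and stabilising the adjacent carbanion inductively. It also needs acyl transfer to outrun protonation to the simple aryl ester, which hot THF favours because the acid proton is held as sparingly soluble CsHF2 while the intramolecular shift is fast. The phenol released is the only free hydroxyl and is hydrogen-bonded to the ketone, which should limit a second arylation.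

Step 9
Reactants: 12 2-[2,4-bis(methoxymethoxy)phenyl]-1-[2-hydroxy-4,6-bis(methoxymethoxy)phenyl]propan-1-one (racemic); 13 3-chloro-3-methylbut-1-yne
Product: 14 2-[2,4-bis(methoxymethoxy)phenyl]-1-[2,4-bis(methoxymethoxy)-6-[(2-methylbut-3-yn-2-yl)oxy]phenyl]propan-1-one (racemic)
Conditions: 13 (2 equiv), DBU (2.5 equiv), CuCl2·2H2O (1 mol%), MeCN, 0 °C → rt
Reagents that add atoms: none
Why: Copper-catalysed propargylic etherification of phenols with tertiary propargyl chlorides tolerates hindered phenoxides, and 12 offers a single free hydroxyl so no site selectivity is required.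

Step 10
Reactants: 14 2-[2,4-bis(methoxymethoxy)phenyl]-1-[2,4-bis(methoxymethoxy)-6-[(2-methylbut-3-yn-2-yl)oxy]phenyl]propan-1-one (racemic)
Product: 16 2-[2,4-bis(methoxymethoxy)phenyl]-1-[2-hydroxy-4,6-bis(methoxymethoxy)-3-(3-methylbut-2-en-1-yl)phenyl]propan-1-one (racemic), via allyl ether 15 (not isolated)
Conditions: H2 (1 atm), Pd/CaCO3 poisoned with Pb(OAc)2, quinoline, toluene, rt; filter; filtrate 110 °C
Reagents that add atoms: none
Why: Semihydrogenation of the terminal alkyne over poisoned palladium gives the 1,1-dimethylallyl ether, whose aromatic Claisen rearrangement should deliver the allyl unit with inversion, as a prenyl group, to C3', the only open ortho position because C1' bears the acyl group.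

Step 11
Reactants: 16 2-[2,4-bis(methoxymethoxy)phenyl]-1-[2-hydroxy-4,6-bis(methoxymethoxy)-3-(3-methylbut-2-en-1-yl)phenyl]propan-1-one (racemic)
Product: 17 2-[2,4-bis(methoxymethoxy)phenyl]-1-[2-methoxy-4,6-bis(methoxymethoxy)-3-(3-methylbut-2-en-1-yl)phenyl]propan-1-one (racemic)
Conditions: MeI (3 equiv), K2CO3, acetone, reflux
Reagents that add atoms: iodomethane, CI
Why: Williamson O-methylation of the single, chelated phenol should proceed under carbonate, which is too weak a base to enolise the hindered ketone to any extent that would cause C-methylation.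

Step 12
Reactants: 17 2-[2,4-bis(methoxymethoxy)phenyl]-1-[2-methoxy-4,6-bis(methoxymethoxy)-3-(3-methylbut-2-en-1-yl)phenyl]propan-1-one (racemic)
Product: 19 glycybenzofuran [4-(6-hydroxy-3-methyl-1-benzofuran-2-yl)-5-methoxy-6-(3-methylbut-2-en-1-yl)benzene-1,3-diol], via tetraphenol ketone 18 (not isolated)
Conditions: HCl (1.25 M in MeOH), 45 °C
Reagents that add atoms: none
Why: Acid-catalysed acetal exchange should remove the four MOM groups, after which the ortho-phenol of ring A adds to the ketone and water is lost to give the aromatic furan (cyclodehydration of a 2-hydroxybenzyl ketone), the mild anhydrous acid being chosen to spare the prenyl group.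

**Compound list**

1 | phloroglucinol | Oc1cc(O)cc(O)c1 | starting material
2 | 3,5-bis(methoxymethoxy)phenol | COCOc1cc(O)cc(OCOC)c1 | intermediate
3 | 3,5-bis(methoxymethoxy)phenyl N,N-diethylcarbamate | CCN(CC)C(=O)Oc1cc(OCOC)cc(OCOC)c1 | intermediate
4 | 3,5-bis(methoxymethoxy)-2-(trimethylsilyl)phenyl N,N-diethylcarbamate | CCN(CC)C(=O)Oc1cc(OCOC)cc(OCOC)c1[Si](C)(C)C | intermediate
5 | 3,5-bis(methoxymethoxy)-2-(trimethylsilyl)phenol | COCOc1cc(OCOC)c([Si](C)(C)C)c(O)c1 | intermediate
6 | 3,5-bis(methoxymethoxy)-2-(trimethylsilyl)phenyl trifluoromethanesulfonate | COCOc1cc(OCOC)c([Si](C)(C)C)c(OS(=O)(=O)C(F)(F)F)c1 | intermediate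
7 | 2,4-dihydroxyphenylacetic acid | OC(=O)Cc1ccc(O)cc1O | starting material
8 | methoxymethyl 2-[2,4-bis(methoxymethoxy)phenyl]acetate (not isolated) | COCOC(=O)Cc1ccc(OCOC)cc1OCOC | intermediate
9 | 2-[2,4-bis(methoxymethoxy)phenyl]acetic acid | OC(=O)Cc1ccc(OCOC)cc1OCOC | intermediate
10 | 2-[2,4-bis(methoxymethoxy)phenyl]propanoic acid (racemic) | CC(C(=O)O)c1ccc(OCOC)cc1OCOC | intermediate
11 | 3,5-bis(methoxymethoxy)benzyne (not isolated) | COCOC1=CC(OCOC)=CC#C1 | intermediate
12 | 2-[2,4-bis(methoxymethoxy)phenyl]-1-[2-hydroxy-4,6-bis(methoxymethoxy)phenyl]propan-1-one (racemic) | CC(C(=O)c1c(O)cc(OCOC)cc1OCOC)c1ccc(OCOC)cc1OCOC | intermediate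
13 | 3-chloro-3-methylbut-1-yne | CC(C)(Cl)C#C | starting material
14 | 2-[2,4-bis(methoxymethoxy)phenyl]-1-[2,4-bis(methoxymethoxy)-6-[(2-methylbut-3-yn-2-yl)oxy]phenyl]propan-1-one (racemic) | CC(C(=O)c1c(OC(C)(C)C#C)cc(OCOC)cc1OCOC)c1ccc(OCOC)cc1OCOC | intermediate
15 | 2-[2,4-bis(methoxymethoxy)phenyl]-1-[2,4-bis(methoxymethoxy)-6-[(2-methylbut-3-en-2-yl)oxy]phenyl]propan-1-one (racemic, not isolated) | CC(C(=O)c1c(OC(C)(C)C=C)cc(OCOC)cc1OCOC)c1ccc(OCOC)cc1OCOC | intermediate
16 | 2-[2,4-bis(methoxymethoxy)phenyl]-1-[2-hydroxy-4,6-bis(methoxymethoxy)-3-(3-methylbut-2-en-1-yl)phenyl]propan-1-one (racemic) | CC(C(=O)c1c(O)c(CC=C(C)C)c(OCOC)cc1OCOC)c1ccc(OCOC)cc1OCOC | intermediate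
17 | 2-[2,4-bis(methoxymethoxy)phenyl]-1-[2-methoxy-4,6-bis(methoxymethoxy)-3-(3-methylbut-2-en-1-yl)phenyl]propan-1-one (racemic) | CC(C(=O)c1c(OC)c(CC=C(C)C)c(OCOC)cc1OCOC)c1ccc(OCOC)cc1OCOC | intermediate
18 | 2-(2,4-dihydroxyphenyl)-1-[4,6-dihydroxy-2-methoxy-3-(3-methylbut-2-en-1-yl)phenyl]propan-1-one (racemic, not isolated) | CC(C(=O)c1c(OC)c(CC=C(C)C)c(O)cc1O)c1ccc(O)cc1O | intermediate
19 | glycybenzofuran, 4-(6-hydroxy-3-methyl-1-benzofuran-2-yl)-5-methoxy-6-(3-methylbut-2-en-1-yl)benzene-1,3-diol | COc1c(CC=C(C)C)c(O)cc(O)c1-c1oc2cc(O)ccc2c1C | target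

**Step count**

Total step count: 12.
Longest linear sequence: 10 steps (steps 1–5, 8, 9–12; 1 → 2 → 3 → 4 → 5 → 6 → 12 → 14 → 16 → 17 → 19).

**Steps most likely to fail**

Step 8. Protonation of the aryl anion may outpace the acyl shift, so that only O-arylation occurs. The carboxylate may also add with eroded regioselectivity, or surplus aryne may arylate the enolisable ketone. The fallback makes the same aryl anion by halogen–metal exchange inside a preformed ester; it sets out from carbamate 3 and acid 10 and returns at ketone 12. Carbamate 3 is lithiated as in step 3 (s-BuLi, TMEDA, THF, −78 °C) and quenched with I2 to give 2-iodo-3,5-bis(methoxymethoxy)phenyl N,N-diethylcarbamate F1. NaOH in EtOH at reflux cleaves the carbamate to 2-iodo-3,5-bis(methoxymethoxy)phenol F2. Esterification with 10 (EDC·HCl, DMAP, CH2Cl2) gives 2-iodo-3,5-bis(methoxymethoxy)phenyl 2-[2,4-bis(methoxymethoxy)phenyl]propanoate F3. Iodine–lithium exchange with n-BuLi in THF at −95 °C should then trigger the anionic ortho-Fries acyl shift through the same four-membered transition state and give 12, with regiochemistry fixed by the position of iodine.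

Step 9. Alkylation of the hydrogen-bonded phenol flanked by the acyl group may stall, or elimination of the tertiary chloride may consume the electrophile first. The fallback replaces propargylation and semihydrogenation by a Tsuji–Trost O-allylation; it sets out from 12 and returns at allyl ether 15. 2-Methylbut-3-en-2-ol is converted with n-BuLi and Boc2O into tert-butyl 2-methylbut-3-en-2-yl carbonate F4. Treating 12 with F4 and Pd(PPh3)4 (zerovalent palladium, catalytic) in THF at 0 °C should give the branched 1,1-dimethylallyl ether 15 directly by attack of the phenoxide on the more substituted allyl terminus. Compound 15 is then heated in toluene as in step 10 to give 16.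

Step 12. Acid may add the C4' hydroxyl across the prenyl double bond (chroman formation) or hydrochlorinate the alkene before the deactivated ketone has cyclodehydrated. The fallback separates deprotection from ring closure and avoids Brønsted acid in the first stage; it sets out from 17 and returns at 18, then 19. TMSOTf with 2,2'-bipyridyl in CH2Cl2 at 0 °C followed by water should convert the aryl MOM ethers, via aryl silyl ethers, into the free phenols, giving tetraphenol ketone 18 as an isolated compound. Compound 18 is then cyclodehydrated with pyridinium p-toluenesulfonate in toluene at 60–80 °C over molecular sieves to give 19. No compound outside the list is made (F0).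

**Further compounds**

F1 | step 8 | 2-iodo-3,5-bis(methoxymethoxy)phenyl N,N-diethylcarbamate | CCN(CC)C(=O)Oc1cc(OCOC)cc(OCOC)c1I
F2 | step 8 | 2-iodo-3,5-bis(methoxymethoxy)phenol | COCOc1cc(OCOC)c(I)c(O)c1
F3 | step 8 | 2-iodo-3,5-bis(methoxymethoxy)phenyl 2-[2,4-bis(methoxymethoxy)phenyl]propanoate (racemic) | CC(C(=O)Oc1cc(OCOC)cc(OCOC)c1I)c1ccc(OCOC)cc1OCOC
F4 | step 9 | tert-butyl 2-methylbut-3-en-2-yl carbonate | C=CC(C)(C)OC(=O)OC(C)(C)C
F0 | step 12 | none | none
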